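Compare the climb with the sag in Tuesday's flask: the readings of target gain 8.3 percentage points between 0.250 min and 1.33 min, then lose 0.7 points by 4.00 min, which is less. Treat the sag as a small correction to a plateau.

| flask | starting material | partner | second substrate | temperature | remark | time |
|---|---|---|---|---|---|---|
| Tuesday's | 0.10 M | 0.095 M | 0.50 M | 80 °C | the very flask that is asked about, followed so far |  |
| Sunday's | 0.10 M | 0.095 M | 0.75 M | 86 °C | run made earlier |  |
| flask | 0.10 M | 0.0950 M | 0.500 M | 80 °C |  | 4.0 min |

- Tuesday's (time / min: target / %): 0.250: 15.5; 0.833: 22.7; 1.33: 23.8; 2.00: 23.6; 3.00: 23.0; 4.00: 23.1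
- Sunday's (time / min: target / %): 0.250: 16.1; 0.833: 19.4; 1.33: 20.6; 2.00: 20.8; 3.00: 20.3; 4.00: 19.6

(scatter of a reading: 0.5 percentage points)

- target that was removed still counts
- steps under discussion: starting material + partner <-> target; second substrate + partner <-> second product; partner + target -> over-reaction product; second substrate <-> dormant form
- additions bring no volume worth counting

- oak: at 4.0 min add partner, 50.0% of the amount charged, then wait 8.0 min
- cedar: change nothing and wait 8.0 min more
- larch: at 4.0 min take out 90% of the target then present, then wait 8.0 min
- elm: at 4.0 min raise the temperature by 10 K, then wait 8.0 min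

1. target, in percent of the starting material first charged, at 4.0 min
2. which option adds most target ("none" when 2 percentage points or less is all one gets) (oak / cedar / larch / elm / none)
3. target present, with what was taken out counted in, in percent of the starting material first charged, after larch
4. target present, with what was taken out counted in, in percent of the starting material first charged, after elm

Reckon by hand. Average the readings at 3.00 min and 4.00 min: 23.1%. The pair at 1.33 min and 2.00 min stands 0.65 points higher, and the two pairs lie 1.83 min apart. Carry that pace on to the last reading and commit to 22.9% at 4.0 min.

Now count unbound starting material as the charge minus target, leaving over-reaction product out of the count. Define ρ, the held ratio, as target per unbound starting material on the plateau: 0.297. In a quasi-equilibrium of starting material + partner <-> target, ρ goes with free partner.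

By this estimate larch takes out 20.6%. Hold ρ, and the remaining charge splits as before, for a total of 38.7%. The weak link is that constant ρ: the readings sag. Reforge it by subtracting the same pace over 8.0 min, which gives 35.9%, my figure for larch.

The forecast says 23.1% (22.5% to 23.7%), best oak, larch 34% and elm 25%, with the caution “Larch and oak are close”. Its larch figure stands lower than mine.

The flask gives 23.0%, best larch, larch 33.9% and elm 13.3%. Larch adds 11 points; oak changes target by −1.3 points.

    starting material + partner ⇌ target (K = 11.5 L mol⁻¹, k = 0.176 L mol⁻¹ s⁻¹, Ea = 66.0 kJ mol⁻¹, ΔH = −34.0 kJ mol⁻¹)
    second substrate + partner ⇌ second product (K = 3.23 L mol⁻¹, k = 0.0492 L mol⁻¹ s⁻¹, Ea = 64.0 kJ mol⁻¹, ΔH = −45.0 kJ mol⁻¹)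
    partner + target → over-reaction product (k = 0.0356 L mol⁻¹ s⁻¹, Ea = 55.0 kJ mol⁻¹)
    second substrate ⇌ dormant form (K = 1.05, k = 0.00309 s⁻¹, Ea = 104 kJ mol⁻¹, ΔH = −46.0 kJ mol⁻¹)
    (constants at 80 °C)

At 1.33 min in Tuesday's flask, target falls back to starting material and partner 14 times faster than it goes on to over-reaction product. At 4.00 min in that flask it is made at 0.753 of the rate at which it is used up, each step taken net. With ρ, the larch reckoning stands 2 points above the flask.

In the neighbour charged with 0.025 M of starting material, free partner is 44.7% of its charge against 31.2% in Tuesday's flask, so ρ scales to 0.424. Times its 62.3% of starting material, that gives 26.4% target. The computed result is 28.0%.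

(Readings and results were generated by integration for substances that don't exist; the scatter is artificial.)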